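Subtract first.

| flask | substrate | partner | free catalyst | impurity | remark | time |
|---|---|---|---|---|---|---|
| dusk | 20 mM | 21 mM | 0.50 mM | 0.36 mM | run made earlier |  |
| flask | 20 mM | 21.0 mM | 0.50 mM | 0.73 mM |  | 6.0 h |

- dusk (time / min: isomer of the product / %, target / %, substrate / %): 2.50: 5.4, 39.6, 53.8; 8.00: 13.0, 58.0, 28.8; 12.0: 17.1, 59.9, 23.4; 20.0: 23.3, 57.6, 19.3; 30.0: 29.6, 53.0, 17.2; 40.0: 34.1, 49.4, 16.5

(each reading ± 0.3 percentage points)

- no earlier run changes the charge of impurity; that part of a forecast is a guess

- share of isomer of the product in isomer of the product plus target at 5.0 s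
- share of isomer of the product in isomer of the product plus target at 6.0 h

I took the fast step as settled. I assumed that free catalyst and impurity consume each other quickly and one to one, and I reckoned with what that leaves free. In the dusk run the impurity is then the limiting reagent.

margin = [free catalyst] − [impurity], both as charged

dusk run: 0.50 mM − 0.36 mM = 0.140 mM

flask: 0.50 mM − 0.73 mM = −0.230 mM

I call this difference, charged free catalyst minus charged impurity, the catalyst margin.

Impurity was the first setting. Going from 0.36 mM to 0.73 mM turns the margin to −0.230 mM, negative. So by hand the flask keeps no free catalyst, and 31.5 % of its impurity stays over.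

Substrate was the second setting. It does not stand in the margin, so changing it moves no part of this reckoning.

The dusk run, with its positive margin, still gained isomer of the product late, from 29.6 % at 30.0 min to 34.1 % at 40.0 min. Its first reading gave a share of 12.0 % at 2.50 min. The share rose after that, so I expected less at 5.0 s. The margin gave me a state, not the share at 6.0 h, which stayed a guess.

The forecast gave 9 % and 45 %, reasoning that “if poisoning is stoichiometric, all catalyst eventually dies”.

The flask gave 9.24 % and 47.4 %.

    substrate + partner ⇌ target (K = 710 M⁻¹, k = 15.0 M⁻¹ min⁻¹)
    substrate + partner ⇌ isomer of the product (K = 1600 M⁻¹, k = 1.50 M⁻¹ min⁻¹)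
    target + free catalyst ⇌ isomer of the product + free catalyst, rate k3*[free catalyst]*[target] forward; the back reaction follows from the equilibrium constant (k = 83.0 M⁻¹ min⁻¹)
    substrate → decomposition product (k = 1.80 × 10⁻⁵ min⁻¹)
    free catalyst + impurity → spent catalyst (k = 1100 M⁻¹ min⁻¹)

At 6.00 h the flask, with its margin of −0.230 mM, held 31.5 % of its impurity, against my 31.5 %, and 0 % free catalyst. Yet isomer of the product went from 14.1 % at 0.600 h to 40.3 % at 6.00 h. The half-life of target for going back through the step to substrate and partner, 0.55 h, is short against that time. A neighbour flask took 0.29 mM of impurity, its other charges as in the flask. Its margin is 0.210 mM, the flask's −0.230 mM plus the impurity not charged, or 42.0 % of the catalyst charged. That neighbour flask held 42.0 % free catalyst at 6.00 h, and its share reached 69.3 %.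

(The numbers in the tables were generated by integration for substances that don't exist; scatter was added.)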